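**Strategy.** The eleven-membered ring of the target (C1–C11) is the 4/9 bicycle of (−)-caryophyllene oxide with one bond removed: the fusion bond C2–C10 of the cyclobutane (C1, C2, C10, C11). The exocyclic methylene on C9 becomes the carboxyl carbon. Everything rests on cutting that fusion bond. A radical generated at C9 from a tertiary α-bromo ester is cyclobutylcarbinyl. Its β-scission breaks C10–C2, creates the C9=C10 enoate and turns the bicycle into the 11-membered ring in one operation, with the trans-epoxide and all fifteen carbons already in place. The precursor is the caryophyllane epoxide carrying bromine and a 2-(trimethylsilyl)ethyl ester on C9. Oxygenation of C11, alkene geometry and benzoylation follow.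

Key step: step 5

Numbering: ring atoms carry the labels of the target's 11-membered ring (C1 = CMe2, C2–C4 = CH2, C5/C6 = epoxide C(Me)/CH, C7 and C8 = CH2, C9 = carboxyl-bearing carbon, C10 = CH, C11 = C–O). The same labels are used for the bicyclic compounds, whose cyclobutane is C1–C2–C10–C11.

Assumption: C9 is an epimer mixture in compounds 2–5, 7 and 9; this centre becomes trigonal in steps 4 and 5.

Assumption: 10 is drawn with C8 and C11 trans across C9=C10 (ester cis to C11), the geometry expected from the radical conformer that can break the fusion bond. The C11 oxidation product is a γ-oxo enoate (a keto ester), and the ring-cis geometry of the target is set at that stage (step 7), so the route does not depend on the geometry of 10.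

**Step 1**
Reactants: 1 (−)-caryophyllene oxide
Product: 3 primary alcohol (CH2OH on C9; C9 epimers), via alkylborane 2 (not isolated)
Conditions: 9-BBN, THF, 0 °C to rt; then NaOH aq, H2O2, 0 °C to rt
Reagents that add atoms: hydrogen peroxide, OO; (9-BBN, B1C2CCCC1CCC2, leaves boron and carbon only in 2)
Why: Anti-Markovnikov hydroboration–oxidation, in which 9-BBN adds only to the 1,1-disubstituted alkene and leaves the trisubstituted epoxide alone, and alkaline peroxide replaces boron by OH with retention; the new C9 stereocentre forms as an epimer mixture (mainly by attack on the more open face), which is harmless because C9 is made trigonal later.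

**Step 2**
Reactants: 3 primary alcohol
Product: 5 carboxylic acid (CO2H on C9; C9 epimers), via aldehyde 4 (not isolated)
Conditions: TEMPO (cat.), NaOCl (cat.), NaClO2, MeCN, phosphate buffer pH 6.7, 35 °C; extraction at pH about 4.5
Reagents that add atoms: sodium chlorite, [Na+].[O-]Cl=O
Why: TEMPO-catalysed oxidation to the aldehyde followed in the same pot by chlorite (Pinnick-type) oxidation to the acid at near-neutral pH, where the epoxide and the cyclobutane are inert and no alkene remains to be chlorinated; no stereocentre is set.

**Step 3**
Reactants: 5 carboxylic acid; 6 2-(trimethylsilyl)ethanol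
Product: 7 2-(trimethylsilyl)ethyl ester (C9 epimers)
Conditions: DCC, DMAP (cat.), CH2Cl2, 0 °C to rt
Reagents that add atoms: 2-(trimethylsilyl)ethanol (6), C[Si](C)(C)CCO
Why: Steglich esterification under neutral carbodiimide/DMAP activation, which spares the acid-sensitive epoxide and installs an ester that fluoride can remove at the end without touching a benzoate.

**Step 4**
Reactants: 7 2-(trimethylsilyl)ethyl ester
Product: 9 tertiary α-bromo ester (Br and ester on C9; either epimer), via lithium enolate 8 (not isolated)
Conditions: LiN(iPr)2 (LDA), THF, −78 °C; then CBr4, −78 °C; aqueous work-up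
Reagents that add atoms: carbon tetrabromide, BrC(Br)(Br)Br; (LiN(iPr)2, [Li+].CC(C)[N-]C(C)C, leaves lithium only in 8)
Why: Ester enolate bromination, in which C9 carries the only enolisable hydrogen and the tetrasubstituted lithium enolate takes electrophilic bromine from CBr4; both epimers at the new C9 centre are acceptable because they give the same radical.

**Step 5**
Reactants: 9 tertiary α-bromo ester
Product: 10 11-membered epoxy enoate (C9=C10, ester cis to C11, C11 still CH2)
Conditions: Bu3SnH (1.3 equiv) and AIBN (0.2 equiv) added over 6 h by syringe pump to 9 in toluene (0.01 M), 90 °C; then KF aq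
Reagents that add atoms: none
Why: Bu3Sn• abstracts bromine from either C9 epimer to give one planar, ester-stabilised tertiary radical at C9 that is cyclobutylcarbinyl; β-scission of the C10–C2 bond forms the C9=C10 π bond and a secondary C2 radical, which takes hydrogen from Bu3SnH and carries the chain. The closest known reaction type is the stannane-mediated fragmentation of cyclobutylcarbinyl radicals, used to expand cyclobutane photoadducts to medium rings and to open pinane skeletons. No ring is closed by bond formation, so no exo or endo mode applies: the 11-membered ring (C1–C11) appears because the zero-atom bridge of the bicyclo[7.2.0]undecane is cut. No stereocentre is created (C2 and C10 lose theirs, C5 and C6 are untouched), and the alkene geometry follows from the conformer in which the C9 p orbital eclipses C10–C2, which places C8 anti to C11. The step needs cleavage of C10–C2 over C10–C11 and scission over direct reduction; the first is secured by the secondary versus primary (neopentyl) product radical, the relief of trans-fused four-ring strain and the better overlap of the fusion bond, the second by the low stationary stannane concentration at 90 °C. The epoxide is two methylene groups away from both radical centres (C9 and C2) and cannot open.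

**Step 6**
Reactants: 10 11-membered epoxy enoate
Product: 12 γ-oxo enoate (C11 ketone; ester cis to C11), via allylic peroxide 11 (not isolated)
Conditions: Rh2(cap)4 (1 mol%; cap = caprolactamate, C6H10NO), t-BuOOH (70% in water, 5 equiv), K2CO3 (0.5 equiv), CH2Cl2, rt
Reagents that add atoms: tert-butyl hydroperoxide, CC(C)(C)OO
Why: Radical allylic γ-oxidation of an α,β-unsaturated ester, in which t-BuOO• abstracts hydrogen from C11 because that radical is delocalised over C11–C10–C9 into the ester (abstraction at C8 gives only a cross-conjugated allyl radical), capture by t-BuOO• gives peroxide 11, and base-induced Kornblum–DeLaMare loss of t-BuOH gives the ketone; epoxide and silyl ester are inert to these near-neutral conditions.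

**Step 7**
Reactants: 12 γ-oxo enoate (ester cis to C11)
Product: 13 γ-oxo enoate (ester trans to C11; C8 and C11 cis in the ring)
Conditions: PhSSPh (10 mol%), hν (400 nm), benzene, rt
Reagents that add atoms: none
Why: Thiyl-radical-catalysed alkene equilibration, in which reversible addition of PhS• to C10 gives a C9 radical that rotates about C9–C10 before PhS• is expelled; the equilibrium should favour the isomer with the ester trans to the C11 acyl group (the two carbonyl groups no longer clash and their dipoles oppose), which is the ring-cis geometry of the target, and recovered 12 is resubmitted.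

**Step 8**
Reactants: 13 γ-oxo enoate (ring-cis)
Product: 14 (11R)-allylic alcohol
Conditions: (S)-2-methyl-CBS-oxazaborolidine (0.5 equiv), catecholborane (2 equiv), toluene, −78 to −40 °C; then MeOH, NaHCO3 aq
Reagents that add atoms: none
Why: Corey–Bakshi–Shibata reduction with 1,2-delivery of hydride to the enone carbonyl; the quaternary C1 flank is taken as the large group and the C10 alkenyl flank as the small one, so the (S)-catalyst should give the 11R alcohol (reagent control of the only new stereocentre), while the ester is trans to C11 and cannot lactonise and catecholborane at low temperature leaves epoxide and ester alone.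

**Step 9**
Reactants: 14 (11R)-allylic alcohol; 15 benzoyl chloride
Product: 16 (11R)-benzoate 2-(trimethylsilyl)ethyl ester
Conditions: BzCl (15), Et3N, DMAP, CH2Cl2, 0 °C to rt
Reagents that add atoms: benzoyl chloride (15), O=C(Cl)c1ccccc1
Why: DMAP-catalysed acylation (nucleophilic catalysis) of the hindered secondary allylic alcohol with retention at C11; no other nucleophilic group is present.

**Step 10**
Reactants: 16 (11R)-benzoate 2-(trimethylsilyl)ethyl ester
Product: 17 target acid CNP0377917.1
Conditions: Bu4NF, THF, 0 °C to rt; then NaH2PO4 aq (pH about 4.5)
Reagents that add atoms: none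
Why: Fluoride-induced β-elimination of the 2-(trimethylsilyl)ethyl ester (attack at silicon, loss of ethylene) frees the carboxylate without hydrolysis, so the benzoate, the epoxide, the alkene geometry and C11 are untouched, and buffered mild acidification gives the acid.

**Compound list**

1 | (−)-caryophyllene oxide | C[C@@]12CC[C@@H]3[C@H](CC3(C)C)C(=C)CC[C@H]1O2 | starting material
2 | B-alkyl-9-BBN adduct of 1 (boron on the former methylene carbon; C9 epimers) | C[C@@]12CC[C@@H]3[C@H](CC3(C)C)C(CB4C5CCCC4CCC5)CC[C@H]1O2 | intermediate (not isolated)
3 | primary alcohol, CH2OH on C9 of the epoxy 4/9 bicycle (C9 epimers) | C[C@@]12CC[C@@H]3[C@H](CC3(C)C)C(CO)CC[C@H]1O2 | intermediate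
4 | aldehyde, CHO on C9 (C9 epimers) | C[C@@]12CC[C@@H]3[C@H](CC3(C)C)C(C=O)CC[C@H]1O2 | intermediate (not isolated)
5 | carboxylic acid, CO2H on C9 (C9 epimers) | C[C@@]12CC[C@@H]3[C@H](CC3(C)C)C(C(=O)O)CC[C@H]1O2 | intermediate
6 | 2-(trimethylsilyl)ethanol | C[Si](C)(C)CCO | starting material
7 | 2-(trimethylsilyl)ethyl ester of 5 (C9 epimers) | C[C@@]12CC[C@@H]3[C@H](CC3(C)C)C(C(=O)OCC[Si](C)(C)C)CC[C@H]1O2 | intermediate
8 | lithium enolate of 7 | C[C@@]12CC[C@@H]3[C@H](CC3(C)C)C(=C([O-])OCC[Si](C)(C)C)CC[C@H]1O2.[Li+] | intermediate (not isolated)
9 | tertiary α-bromo 2-(trimethylsilyl)ethyl ester, Br and ester on C9 (either epimer), key-step precursor | C[C@@]12CC[C@@H]3[C@H](CC3(C)C)C(Br)(C(=O)OCC[Si](C)(C)C)CC[C@H]1O2 | intermediate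
10 | 2-(trimethylsilyl)ethyl (5R,6R,9Z)-5,6-epoxy-1,1,5-trimethylcycloundec-9-ene-9-carboxylate (route numbering; ester cis to C11), key-step product | CC1(C)CCC[C@@]2(C)O[C@@H]2CC/C(C(=O)OCC[Si](C)(C)C)=C/C1 | intermediate
11 | 11-(tert-butylperoxy) derivative of 10 (C11 epimers) | CC1(C)CCC[C@@]2(C)O[C@@H]2CC/C(C(=O)OCC[Si](C)(C)C)=C/C1OOC(C)(C)C | intermediate (not isolated)
12 | 11-oxo enoate, 9Z (ester cis to the C11 ketone) | CC1(C)CCC[C@@]2(C)O[C@@H]2CC/C(C(=O)OCC[Si](C)(C)C)=C/C1=O | intermediate
13 | 11-oxo enoate, 9E (ester trans to the C11 ketone; C8 and C11 cis in the ring) | CC1(C)CCC[C@@]2(C)O[C@@H]2CC/C(C(=O)OCC[Si](C)(C)C)=C\C1=O | intermediate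
14 | (5R,6R,9E,11R)-11-hydroxy enoate 2-(trimethylsilyl)ethyl ester | CC1(C)CCC[C@@]2(C)O[C@@H]2CC/C(C(=O)OCC[Si](C)(C)C)=C\[C@H]1O | intermediate
15 | benzoyl chloride | O=C(Cl)c1ccccc1 | starting material
16 | (5R,6R,9E,11R)-11-benzoyloxy enoate 2-(trimethylsilyl)ethyl ester | CC1(C)CCC[C@@]2(C)O[C@@H]2CC/C(C(=O)OCC[Si](C)(C)C)=C\[C@H]1OC(=O)c1ccccc1 | intermediate
17 | (5R,6R,9E,11R)-11-benzoyloxy-5,6-epoxy-1,1,5-trimethylcycloundec-9-ene-9-carboxylic acid (route numbering), CNP0377917.1 | CC1(C)CCC[C@@]2(C)O[C@@H]2CC/C(C(=O)O)=C\[C@H]1OC(=O)c1ccccc1 | target

**Totals**

Total step count: 10. Longest linear sequence: 10 steps, from 1 to 17.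

**Steps most likely to fail**

Step 5. Hydrogen transfer from the stannane to the ester-stabilised C9 radical may outrun β-scission, which would return the debrominated bicycle; cleavage towards C11 instead of C2 is the second way to lose material. Fallback: the hydrogen donor is removed from the scission event by switching to a bromine-atom-transfer chain. Setting out from 9, (Bu3Sn)2 (10–20 mol%) with sunlamp irradiation in benzene at 80 °C (0.2 M) should let the ring-opened C2 radical take bromine from a second molecule of 9. This gives the ring-expanded secondary bromide F1 (the 2-bromo derivative of 10, C2 epimers). F1 is then reduced with Bu3SnH/AIBN in benzene at 80 °C, which comes back to the route at 10.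

Step 6. Hydrogen abstraction may be slow at the neopentyl C11 or may compete at C8, and the peroxide may epoxidise the electron-poor alkene of the product. Fallback: polar oxygenation through the dienolate. Setting out from 10, LiN(iPr)2/HMPA in THF at −78 °C removes a C11 hydrogen (cis to the ester in 10), and PhSeBr selenenylates the dienolate at C9 to give the α-phenylseleno β,γ-unsaturated ester F2. H2O2/pyridine in CH2Cl2 at 0 °C forms the selenoxide, whose [2,3] shift and selenenate hydrolysis give the 11-hydroxy enoate F3 (C11 epimers, geometry as formed). F3 is oxidised at once with Dess–Martin periodinane/NaHCO3, because an isomer with the ester cis to the hydroxyl could lactonise. This comes back to the route at 12; any 13 present is simply carried through step 7.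

Step 8. Facial selectivity may be poor because both flanks of the ketone are bulky and the ring adds its own bias. Fallback: substrate-controlled reduction with separation and recycling. Setting out from 13, Luche reduction (NaBH4, CeCl3·7H2O, MeOH, −78 °C) gives 14 together with the (11S)-alcohol F4. The two are diastereomers and are separated by chromatography, and F4 is oxidised back to 13 with Dess–Martin periodinane and resubmitted. The fallback comes back to the route at 14.

**Further compounds**

F1 | step 5 | 2-bromo derivative of 10 (C2 epimers) | CC1(C)C(Br)CC[C@@]2(C)O[C@@H]2CC/C(C(=O)OCC[Si](C)(C)C)=C/C1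
F2 | step 6 | 9-phenylseleno Δ10 ester (β,γ-unsaturated; C9 epimers) | CC1(C)CCC[C@@]2(C)O[C@@H]2CCC(C(=O)OCC[Si](C)(C)C)([Se]c2ccccc2)C=C1
F3 | step 6 | 11-hydroxy enoate (C11 epimers, alkene geometry as formed) | CC1(C)CCC[C@@]2(C)O[C@@H]2CCC(C(=O)OCC[Si](C)(C)C)=CC1O
F4 | step 8 | (11S)-hydroxy enoate, C11 epimer of 14 | CC1(C)CCC[C@@]2(C)O[C@@H]2CC/C(C(=O)OCC[Si](C)(C)C)=C\[C@@H]1O
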